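**Retrosynthetic overview**
- The phenol is unmasked last from its benzyl ether; the (E)-bromomethylidene comes from an (E)-alkenyl boronate (bromodeboronation with retention), itself from cross-metathesis of the exo-methylene compound made from the cyclopentanone.
- The cyclopentanone comes from a 1,5-dimethyl-5-arylcyclopentene by hydroboration on the face opposite the aryl group (sets the secondary methyl cis to aryl) and oxidation; the aryl bromide is introduced para to the ether oxygen at the alcohol stage.
- The cyclopentene (second and last ring formed) comes from ring-closing metathesis of a 1,6-diene, made from a 3-butenyl-3-methylbenzofuranone via its Weinreb amide and methyl ketone.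
- Key C–C bond: enantioselective Michael addition of 3,6-dimethylbenzofuran-2(3H)-one to acrolein, which creates the quaternary benzylic stereocentre.
- The benzofuranone (first ring formed, later opened) comes from α-arylation of tert-butyl propanoate with 2-bromo-5-methylanisole, then HBr-mediated demethylation and lactonisation.

The cinchona-derived thiourea is used as the pseudoenantiomer that delivers the (S)-configured Michael adduct.

**Route**

Step 1
Reactants: 1 2-bromo-5-methylanisole; 2 tert-butyl propanoate
Product: 4 tert-butyl 2-(2-methoxy-4-methylphenyl)propanoate (racemic), via lithium enolate 3 (not isolated)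
Conditions: Cy2NH, n-BuLi, toluene, 0 °C; 2, 0 °C; then 1, Pd(dba)2 (2 mol%), P(t-Bu)3 (2 mol%), rt
Reagents that add atoms: none
Why: Palladium-catalysed α-arylation of a pre-formed ester enolate couples the aryl bromide once at the α-carbon, the tert-butyl ester suppresses Claisen self-condensation, and the racemic centre formed here is erased in step 3.

Step 2
Reactants: 4 tert-butyl 2-(2-methoxy-4-methylphenyl)propanoate
Product: 6 3,6-dimethyl-1-benzofuran-2(3H)-one (racemic), via hydroxy acid 5 (not isolated)
Conditions: 48% aq. HBr, AcOH, reflux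
Reagents that add atoms: none
Why: Hot HBr cleaves the aryl methyl ether and the tert-butyl ester, and the resulting ortho-hydroxyaryl propanoic acid undergoes acid-catalysed lactonisation to the five-membered aryl lactone, which masks the phenol and acidifies the benzylic C–H.

Step 3
Reactants: 6 3,6-dimethyl-1-benzofuran-2(3H)-one; 7 acrolein
Product: 8 3-[(3S)-3,6-dimethyl-2-oxo-2,3-dihydro-1-benzofuran-3-yl]propanal
Conditions: 9-amino-9-deoxy-epi-quinidine or 9-amino-9-deoxy-epi-quinine 3,5-bis(trifluoromethyl)phenyl thiourea (10 mol%; pseudoenantiomer chosen for the required face), toluene, −30 °C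
Reagents that add atoms: none
Why: Organocatalytic asymmetric Michael addition in which the quinuclidine nitrogen forms a chiral ion pair with the aromatic 2-oxidobenzofuran enolate while the thiourea binds acrolein, so C-3 attacks on one face and the quaternary benzylic stereocentre (later C-1 of the cyclopentane) is set as (S) and cannot racemise.

Step 4
Reactants: 8 3-[(3S)-3,6-dimethyl-2-oxo-2,3-dihydro-1-benzofuran-3-yl]propanal
Product: 9 (3S)-3-(but-3-en-1-yl)-3,6-dimethyl-1-benzofuran-2(3H)-one
Conditions: Ph3PCH3Br, KN(SiMe3)2, THF, 0 °C; then 8, −78 → 0 °C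
Reagents that add atoms: methyltriphenylphosphonium bromide, C[P+](c1ccccc1)(c1ccccc1)c1ccccc1.[Br-]
Why: Wittig methylenation is far faster at the unhindered aldehyde than at the α-quaternary aryl lactone at low temperature and leaves the stereocentre untouched.

Step 5
Reactants: 9 (3S)-3-(but-3-en-1-yl)-3,6-dimethyl-1-benzofuran-2(3H)-one
Product: 10 (2S)-2-(2-hydroxy-4-methylphenyl)-N-methoxy-N,2-dimethylhex-5-enamide
Conditions: MeNH(OMe)·HCl, AlMe3, CH2Cl2, 0 °C → rt; then cold 1 M HCl
Reagents that add atoms: N,O-dimethylhydroxylamine hydrochloride, CNOC.Cl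
Why: Weinreb aminolysis, in which the aluminium amide opens the activated aryl ester to the N-methoxy-N-methylamide and frees the phenol.

Step 6
Reactants: 10 (2S)-2-(2-hydroxy-4-methylphenyl)-N-methoxy-N,2-dimethylhex-5-enamide
Product: 11 (2S)-2-[2-(benzyloxy)-4-methylphenyl]-N-methoxy-N,2-dimethylhex-5-enamide
Conditions: BnBr, K2CO3, DMF, rt
Reagents that add atoms: benzyl bromide, BrCc1ccccc1
Why: Williamson etherification gives a benzyl ether that tolerates the organolithium, ylide, borane, ruthenium, titanium and copper reagents used later and can be removed without hydrogenation.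

Step 7
Reactants: 11 (2S)-2-[2-(benzyloxy)-4-methylphenyl]-N-methoxy-N,2-dimethylhex-5-enamide
Product: 12 (3S)-3-[2-(benzyloxy)-4-methylphenyl]-3-methylhept-6-en-2-one
Conditions: MeLi, THF, −78 → 0 °C; then H2O
Reagents that add atoms: methyllithium, [Li]C
Why: Weinreb ketone synthesis, where the chelated tetrahedral intermediate persists until work-up so methyllithium adds only once, giving the methyl ketone whose carbonyl carbon becomes C-2 of the ring.

Step 8
Reactants: 12 (3S)-3-[2-(benzyloxy)-4-methylphenyl]-3-methylhept-6-en-2-one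
Product: 13 2-(benzyloxy)-1-[(3R)-2,3-dimethylhepta-1,6-dien-3-yl]-4-methylbenzene
Conditions: Ph3PCH3Br, KOt-Bu, toluene, 90 °C
Reagents that add atoms: methyltriphenylphosphonium bromide, C[P+](c1ccccc1)(c1ccccc1)c1ccccc1.[Br-]
Why: Wittig methylenation under forcing conditions converts the hindered ketone into the 1,1-disubstituted alkene, and the adjacent centre is quaternary so nothing can epimerise (the descriptor changes only through CIP priorities).

Step 9
Reactants: 13 2-(benzyloxy)-1-[(3R)-2,3-dimethylhepta-1,6-dien-3-yl]-4-methylbenzene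
Product: 14 2-(benzyloxy)-1-[(1R)-1,2-dimethylcyclopent-2-en-1-yl]-4-methylbenzene
Conditions: second-generation Grubbs catalyst (5 mol%), CH2Cl2, 40 °C
Reagents that add atoms: none
Why: Ring-closing metathesis of the 1,6-diene closes the cyclopentene with loss of ethene, helped by the quaternary carbon in the tether.

Step 10
Reactants: 14 2-(benzyloxy)-1-[(1R)-1,2-dimethylcyclopent-2-en-1-yl]-4-methylbenzene
Product: 16 (1R,2R,3R)-3-[2-(benzyloxy)-4-methylphenyl]-2,3-dimethylcyclopentan-1-ol, via alkylborane 15 (not isolated)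
Conditions: BH3·THF, THF, 0 °C → rt; then 3 M NaOH, 30% H2O2, 0 °C → rt
Reagents that add atoms: hydrogen peroxide, OO; borane–tetrahydrofuran, B.C1CCOC1 (boron of 15)
Why: Hydroboration–oxidation adds B–H syn with boron on the less substituted carbon and hydrogen delivered to C-2 from the face opposite the bulky ortho-substituted aryl group, so the secondary methyl ends up cis to the aryl group (2R), and oxidation proceeds with retention.

Step 11
Reactants: 16 (1R,2R,3R)-3-[2-(benzyloxy)-4-methylphenyl]-2,3-dimethylcyclopentan-1-ol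
Product: 17 (1R,2R,3R)-3-[2-(benzyloxy)-5-bromo-4-methylphenyl]-2,3-dimethylcyclopentan-1-ol
Conditions: NBS, MeCN, 0 °C → rt, dark
Reagents that add atoms: N-bromosuccinimide, O=C1CCC(=O)N1Br
Why: Electrophilic aromatic bromination occurs para to the benzyloxy group (ortho to the ring methyl), the only strongly activated unhindered position, and is done while no alkene is present.

Step 12
Reactants: 17 (1R,2R,3R)-3-[2-(benzyloxy)-5-bromo-4-methylphenyl]-2,3-dimethylcyclopentan-1-ol
Product: 18 (2R,3R)-3-[2-(benzyloxy)-5-bromo-4-methylphenyl]-2,3-dimethylcyclopentan-1-one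
Conditions: n-Pr4N[RuO4] (5 mol%), NMO, 4 Å MS, CH2Cl2, rt
Reagents that add atoms: none
Why: Ley–Griffith oxidation gives the ketone under neutral conditions, so the kinetically set and thermodynamically less favoured cis aryl/methyl arrangement at C-2 is not epimerised.

Step 13
Reactants: 18 (2R,3R)-3-[2-(benzyloxy)-5-bromo-4-methylphenyl]-2,3-dimethylcyclopentan-1-one
Product: 19 1-(benzyloxy)-4-bromo-2-[(1R,2S)-1,2-dimethyl-3-methylidenecyclopentyl]-5-methylbenzene
Conditions: Cp2TiMe2, toluene/THF, 65 °C, dark
Reagents that add atoms: dimethyltitanocene Cp2TiMe2, C[Ti](C)(C1C=CC=C1)C1C=CC=C1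
Why: Petasis methylenation through Cp2Ti=CH2 and an oxatitanacyclobutane is non-basic, so the epimerisable α-stereocentre survives where a basic phosphorus ylide would risk equilibration (the 2S label is a CIP change only).

Step 14
Reactants: 19 1-(benzyloxy)-4-bromo-2-[(1R,2S)-1,2-dimethyl-3-methylidenecyclopentyl]-5-methylbenzene; 20 vinylboronic acid pinacol ester
Product: 21 2-[(E)-{(2S,3R)-3-[2-(benzyloxy)-5-bromo-4-methylphenyl]-2,3-dimethylcyclopentylidene}methyl]-4,4,5,5-tetramethyl-1,3,2-dioxaborolane
Conditions: 20 (5 equiv), second-generation Hoveyda–Grubbs catalyst (10 mol%), 1,4-benzoquinone (10 mol%), CH2Cl2, 40 °C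
Reagents that add atoms: none
Why: Olefin cross-metathesis of the 1,1-disubstituted alkene with excess vinyl boronate gives the trisubstituted alkenyl boronate with the boryl group anti to the branched C-2 side (E), and benzoquinone suppresses ruthenium hydride alkene migration.

Step 15
Reactants: 21 the (E)-alkenyl pinacol boronate
Product: 22 1-(benzyloxy)-4-bromo-2-[(1R,2R,3E)-3-(bromomethylidene)-1,2-dimethylcyclopentyl]-5-methylbenzene
Conditions: CuBr2 (3 equiv), THF/MeOH/H2O, 70 °C
Reagents that add atoms: CuBr2, [Cu+2].[Br-].[Br-]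
Why: Copper-mediated bromodeboronation (boron-to-copper transmetalation, then C–Br bond formation) replaces boron by bromine with retention of alkene geometry and without a carbocation, so the E geometry and C-2 are preserved.

Step 16
Reactants: 22 1-(benzyloxy)-4-bromo-2-[(1R,2R,3E)-3-(bromomethylidene)-1,2-dimethylcyclopentyl]-5-methylbenzene
Product: 23 4-bromo-2-[(1R,2R,3E)-3-(bromomethylidene)-1,2-dimethylcyclopentyl]-5-methylphenol
Conditions: BCl3, C6HMe5, CH2Cl2, −78 °C; then H2O
Reagents that add atoms: none
Why: Lewis-acid O-debenzylation at −78 °C, with pentamethylbenzene trapping the benzyl cation by Friedel–Crafts benzylation, frees the phenol without touching the aryl bromide, the vinyl bromide or the alkene.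

**Compound list**
1 | 2-bromo-5-methylanisole (1-bromo-2-methoxy-4-methylbenzene) | COc1cc(C)ccc1Br | starting material
2 | tert-butyl propanoate | CCC(=O)OC(C)(C)C | starting material
3 | lithium enolate of tert-butyl propanoate (lithium 1-tert-butoxyprop-1-en-1-olate) | CC=C([O-])OC(C)(C)C.[Li+] | intermediate (not isolated)
4 | tert-butyl 2-(2-methoxy-4-methylphenyl)propanoate, racemic | CC(C(=O)OC(C)(C)C)c1ccc(C)cc1OC | intermediate
5 | 2-(2-hydroxy-4-methylphenyl)propanoic acid, racemic | CC(C(=O)O)c1ccc(C)cc1O | intermediate (not isolated)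
6 | 3,6-dimethyl-1-benzofuran-2(3H)-one, racemic | CC1C(=O)Oc2cc(C)ccc12 | intermediate
7 | acrolein (prop-2-enal) | C=CC=O | starting material
8 | 3-[(3S)-3,6-dimethyl-2-oxo-2,3-dihydro-1-benzofuran-3-yl]propanal | O=CCC[C@]1(C)C(=O)Oc2cc(C)ccc21 | intermediate
9 | (3S)-3-(but-3-en-1-yl)-3,6-dimethyl-1-benzofuran-2(3H)-one | C=CCC[C@]1(C)C(=O)Oc2cc(C)ccc21 | intermediate
10 | (2S)-2-(2-hydroxy-4-methylphenyl)-N-methoxy-N,2-dimethylhex-5-enamide | C=CCC[C@](C)(C(=O)N(C)OC)c1ccc(C)cc1O | intermediate
11 | (2S)-2-[2-(benzyloxy)-4-methylphenyl]-N-methoxy-N,2-dimethylhex-5-enamide | C=CCC[C@](C)(C(=O)N(C)OC)c1ccc(C)cc1OCc1ccccc1 | intermediate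
12 | (3S)-3-[2-(benzyloxy)-4-methylphenyl]-3-methylhept-6-en-2-one | C=CCC[C@](C)(C(C)=O)c1ccc(C)cc1OCc1ccccc1 | intermediate
13 | 2-(benzyloxy)-1-[(3R)-2,3-dimethylhepta-1,6-dien-3-yl]-4-methylbenzene | C=CCC[C@](C)(C(C)=C)c1ccc(C)cc1OCc1ccccc1 | intermediate
14 | 2-(benzyloxy)-1-[(1R)-1,2-dimethylcyclopent-2-en-1-yl]-4-methylbenzene | CC1=CCC[C@@]1(C)c1ccc(C)cc1OCc1ccccc1 | intermediate
15 | {(1R,2S,3R)-3-[2-(benzyloxy)-4-methylphenyl]-2,3-dimethylcyclopentyl}borane (boron trans to the aryl group and to the C-2 methyl) | Cc1ccc(c(OCc2ccccc2)c1)[C@]1(C)CC[C@@H](B)[C@@H]1C | intermediate (not isolated)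
16 | (1R,2R,3R)-3-[2-(benzyloxy)-4-methylphenyl]-2,3-dimethylcyclopentan-1-ol (C-2 methyl cis to aryl, OH trans to aryl) | Cc1ccc(c(OCc2ccccc2)c1)[C@]1(C)CC[C@@H](O)[C@@H]1C | intermediate
17 | (1R,2R,3R)-3-[2-(benzyloxy)-5-bromo-4-methylphenyl]-2,3-dimethylcyclopentan-1-ol | Cc1cc(OCc2ccccc2)c(cc1Br)[C@]1(C)CC[C@@H](O)[C@@H]1C | intermediate
18 | (2R,3R)-3-[2-(benzyloxy)-5-bromo-4-methylphenyl]-2,3-dimethylcyclopentan-1-one (C-2 methyl cis to aryl) | Cc1cc(OCc2ccccc2)c(cc1Br)[C@]1(C)CCC(=O)[C@@H]1C | intermediate
19 | 1-(benzyloxy)-4-bromo-2-[(1R,2S)-1,2-dimethyl-3-methylidenecyclopentyl]-5-methylbenzene | Cc1cc(OCc2ccccc2)c(cc1Br)[C@]1(C)CCC(=C)[C@@H]1C | intermediate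
20 | vinylboronic acid pinacol ester (2-ethenyl-4,4,5,5-tetramethyl-1,3,2-dioxaborolane) | C=CB1OC(C)(C)C(C)(C)O1 | starting material
21 | 2-[(E)-{(2S,3R)-3-[2-(benzyloxy)-5-bromo-4-methylphenyl]-2,3-dimethylcyclopentylidene}methyl]-4,4,5,5-tetramethyl-1,3,2-dioxaborolane (boron cis to the ring CH2) | Cc1cc(OCc2ccccc2)c(cc1Br)[C@]1(C)CC/C(=C\B2OC(C)(C)C(C)(C)O2)[C@@H]1C | intermediate
22 | 1-(benzyloxy)-4-bromo-2-[(1R,2R,3E)-3-(bromomethylidene)-1,2-dimethylcyclopentyl]-5-methylbenzene | Cc1cc(OCc2ccccc2)c(cc1Br)[C@]1(C)CC/C(=C\Br)[C@@H]1C | intermediate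
23 | 4-bromo-2-[(1R,2R,3E)-3-(bromomethylidene)-1,2-dimethylcyclopentyl]-5-methylphenol | Cc1cc(O)c([C@]2(C)CC/C(=C\Br)[C@@H]2C)cc1Br | target

**Totals and risks**
Total step count: 16. Longest linear sequence: 16 steps (1 → 23); all other inputs are commercial.

Steps most likely to fail:

Step 3 (enantioselectivity with a 3-alkyl benzofuranone; acrolein oligomerisation). The fallback sets out from 6 and rejoins at 9, replacing catalytic enantiocontrol by a classical resolution. The Michael addition to 7 is run with an achiral base (Et3N 5 mol%, toluene, 0 °C) to give the racemic aldehyde 3-(3,6-dimethyl-2-oxo-2,3-dihydro-1-benzofuran-3-yl)propanal F1. F1 is methylenated as in step 4 to the racemic butenyl lactone F2. F2 is opened with (S)-1-phenylethylamine (toluene, 60 °C) to two diastereomeric phenol amides, the (2S)-amide F3 and the (2R)-amide F4, which are separated by crystallisation or chromatography. F3 is heated with TsOH·H2O in toluene, which relactonises it to enantiopure 9 and releases the amine.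

Step 10 (facial selectivity of the hydroboration). The fallback sets out from 14 and rejoins at 16, fixing the stereocentre by a directing group instead of steric approach alone. 14 is epoxidised with mCPBA (NaHCO3, CH2Cl2, 0 °C) to the epoxide F5, with oxygen on the face away from the aryl group; any minor face isomer is removed by chromatography. F5 is isomerised with LiNEt2 (Et2O, reflux; proton removal from the methyl group) to the exo-methylene allylic alcohol F6. F6 is hydrogenated with [Ir(cod)(PCy3)(py)]PF6 (2 mol%), H2 (1 atm), CH2Cl2; the hydroxyl group binds iridium and directs hydrogen to its own face of the exocyclic alkene, giving 16.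

Step 14 (cross-metathesis of a hindered 1,1-disubstituted alkene). The fallback sets out from 18 and rejoins at 21, bypassing 19. It is a boron–Wittig olefination of the ketone with LiCH(Bpin)2 (from CH2(Bpin)2 and lithium 2,2,6,6-tetramethylpiperidide, THF, 0 °C; then 18, −78 °C → rt). The stabilised α-boryl carbanion adds to the ketone and syn B–O elimination gives 21 with the remaining boryl group anti to the branched α-carbon. No new isolable compound is formed.

**Further compounds**
F1 | step 3 | 3-(3,6-dimethyl-2-oxo-2,3-dihydro-1-benzofuran-3-yl)propanal (racemic) | O=CCCC1(C)C(=O)Oc2cc(C)ccc21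
F2 | step 3 | 3-(but-3-en-1-yl)-3,6-dimethyl-1-benzofuran-2(3H)-one (racemic) | C=CCCC1(C)C(=O)Oc2cc(C)ccc21
F3 | step 3 | (2S)-2-(2-hydroxy-4-methylphenyl)-2-methyl-N-[(1S)-1-phenylethyl]hex-5-enamide | C=CCC[C@](C)(C(=O)N[C@@H](C)c1ccccc1)c1ccc(C)cc1O
F4 | step 3 | (2R)-2-(2-hydroxy-4-methylphenyl)-2-methyl-N-[(1S)-1-phenylethyl]hex-5-enamide | C=CCC[C@@](C)(C(=O)N[C@@H](C)c1ccccc1)c1ccc(C)cc1O
F5 | step 10 | (1S,2S,5R)-2-[2-(benzyloxy)-4-methylphenyl]-1,2-dimethyl-6-oxabicyclo[3.1.0]hexane | Cc1ccc(c(OCc2ccccc2)c1)[C@]1(C)CC[C@H]2O[C@@]12C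
F6 | step 10 | (1R,3R)-3-[2-(benzyloxy)-4-methylphenyl]-3-methyl-2-methylidenecyclopentan-1-ol | Cc1ccc(c(OCc2ccccc2)c1)[C@]1(C)CC[C@@H](O)C1=C
F0 | step 14 | none | none
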